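The cyclohexadienone ring (C3a, C4, C5, C6, C7, C7a) is opened at C3a–C4, the two ends of a hexatriene C3a=C7a–C7=C6–C5=C4. In the precursor O1 does not yet sit on C7a: it is bound to the future allyl carbon C2′, so that O1, C2, C3, C3a, C1′ and C2′ form a temporary dihydropyran made by an asymmetric hetero-Diels–Alder reaction. A thermal 6π electrocyclisation of the silyl trienol ether closes the carbocycle, sets quaternary C3a opposite to the pseudoaxial C3 methyl group and leaves C1′=C2′–O1 as an enol ether. Acid then moves O1 from C2′ to C7a, and a Wittig reaction completes the allyl group.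

Key step: step 8

Atom labels: benzofuranone numbering of the target (O1, C2, C3, C3a, C4 to C7, C7a). The allyl carbons are C1′ to C3′, counted outwards from C3a.

Assumption: the (1R,2S)-aminoindanol-derived chromium complex of step 2 is taken to give the 2R pyran. Its mirror-image complex would be used if the sense of induction is the opposite.

Step 1
Reactants: 1 pent-1-en-3-one
Product: 2 (Z)-triethyl(penta-1,3-dien-3-yloxy)silane
Conditions: Et3SiOTf, Et3N, Et2O, 0 °C
Reagents that add atoms: triethylsilyl trifluoromethanesulfonate, CC[Si](CC)(CC)OS(=O)(=O)C(F)(F)F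
Why: Soft enolisation of the ethyl ketone (silyl enol ether formation) should give the 2-silyloxydiene as the Z enol ether, in which methyl and oxygen are cis, so the methyl group points outward in the s-cis diene.

Step 2
Reactants: 2 (Z)-triethyl(penta-1,3-dien-3-yloxy)silane; 3 3,4,5-trimethoxybenzaldehyde
Product: 4 (2R,3R)-3-methyl-4-(triethylsilyloxy)-2-(3,4,5-trimethoxyphenyl)-3,6-dihydro-2H-pyran (2,3-cis)
Conditions: CrCl(L) 5 mol % [L = dianion of (1R,2S)-1-{[3-(adamantan-1-yl)-2-hydroxy-5-methylbenzylidene]amino}-2,3-dihydro-1H-inden-2-ol], 4 Å MS, EtOAc, rt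
Reagents that add atoms: none
Why: In this catalysed hetero-Diels–Alder reaction the enol-ether carbon bonds to the aldehyde carbon and oxygen to the CH2 terminus, the endo transition state puts the outward methyl group cis to the aryl group (C2/C3 cis), and the chiral complex of trivalent chromium selects the aldehyde face that makes C2 R.

Step 3
Reactants: 4 (2R,3R)-3-methyl-4-(triethylsilyloxy)-2-(3,4,5-trimethoxyphenyl)-3,6-dihydro-2H-pyran
Product: 5 (2R,3R)-3-methyl-2-(3,4,5-trimethoxyphenyl)-3,6-dihydro-2H-pyran-4-yl trifluoromethanesulfonate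
Conditions: CsF, PhNTf2, DME, rt
Reagents that add atoms: N-phenylbis(trifluoromethanesulfonimide), O=S(=O)(N(c1ccccc1)S(=O)(=O)C(F)(F)F)C(F)(F)F
Why: Fluoride cleaves the Si–O bond and the regiodefined enolate is O-sulfonylated (enol triflate formation), so the double bond stays at C3a=C1′ and C3 is not enolised.

Step 4
Reactants: 6 2,2-dimethoxyacetaldehyde (dried)
Product: 7 rac-1,1-dimethoxybut-3-yn-2-ol
Conditions: HC≡CMgBr, THF, 0 °C; aqueous work-up
Reagents that add atoms: ethynylmagnesium bromide, C#C[Mg]Br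
Why: This is a Grignard addition of the acetylide to the aldehyde, and the racemic carbinol centre (future C5) is erased in step 7.

Step 5
Reactants: 7 rac-1,1-dimethoxybut-3-yn-2-ol
Product: 8 rac-3,4,4-trimethoxybut-1-yne
Conditions: NaH, MeI, THF, 0 °C to rt
Reagents that add atoms: iodomethane, CI
Why: A Williamson ether synthesis on the alkoxide installs the future C5 methoxy group while the acetal and the terminal alkyne stay untouched.

Step 6
Reactants: 5 (2R,3R)-3-methyl-2-(3,4,5-trimethoxyphenyl)-3,6-dihydro-2H-pyran-4-yl trifluoromethanesulfonate; 8 rac-3,4,4-trimethoxybut-1-yne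
Product: 9 4,5,5-trimethoxy-1-[(2R,3S)-3-methyl-2-(3,4,5-trimethoxyphenyl)-3,6-dihydro-2H-pyran-4-yl]pent-2-yn-1-one (both epimers at the chain methoxy carbon)
Conditions: CO (1 atm), PdCl2(PPh3)2 5 mol %, CuI 5 mol %, Et3N, THF, rt
Reagents that add atoms: carbon monoxide, [C-]#[O+]
Why: In this carbonylative Sonogashira coupling the alkenyl triflate adds oxidatively to zerovalent palladium, CO inserts and the acylpalladium species couples with the copper acetylide, which attaches C7a, C7, C6, C5 and C4 to C3a in one step.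

Step 7
Reactants: 9 4,5,5-trimethoxy-1-[(2R,3S)-3-methyl-2-(3,4,5-trimethoxyphenyl)-3,6-dihydro-2H-pyran-4-yl]pent-2-yn-1-one
Product: 11 (2E,4Z)-3,4,5-trimethoxy-1-[(2R,3S)-3-methyl-2-(3,4,5-trimethoxyphenyl)-3,6-dihydro-2H-pyran-4-yl]penta-2,4-dien-1-one, via methanol adduct 10 (not isolated)
Conditions: NaOMe, MeOH, 0 to 60 °C
Reagents that add atoms: methanol, CO
Why: Methoxide adds to the ynone at C6 (oxa-Michael addition), reversible addition equilibrates the enone to the E isomer with C7a and C5 cis, and vinylogous E1cB loss of methanol from the acetal (C5–H is γ to the carbonyl) extends the push–pull system to the terminal enol ether.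

Step 8
Reactants: 11 (2E,4Z)-3,4,5-trimethoxy-1-[(2R,3S)-3-methyl-2-(3,4,5-trimethoxyphenyl)-3,6-dihydro-2H-pyran-4-yl]penta-2,4-dien-1-one
Product: 14 (4R,5S,6S)-9,10-dimethoxy-5-methyl-4-(3,4,5-trimethoxyphenyl)-3-oxaspiro[5.5]undeca-1,8,10-trien-7-one, via silyl tetraene 12 (not isolated), via cyclohexadiene 13 (not isolated)
Conditions: KN(SiMe3)2, THF, −78 °C; TBSCl; solvent change to toluene, 130 °C (sealed); then PPTS (cat.), CH2Cl2, rt
Reagents that add atoms: none
Why: γ-Deprotonation at C2′H2 and O-silylation give tetraene 12, whose segment C3a=C7a–C7=C6–C5=C4 is a hexatriene with C7a and C5 already cis on the central double bond; on heating, a thermal disrotatory 6π electrocyclisation joins the termini C3a and C4 to give 13, and acid-catalysed vinylogous loss of TBSOMe (the silyl dienol ether expels the C4 methoxy group) unveils dienone 14. The closest known reaction type is the thermal electrocyclisation of silyloxy-substituted (Z)-hexatrienes to cyclohexadienes, which also tolerates a fully substituted terminus. One ring is closed, the six-membered carbocycle, in a pericyclic 6π mode that makes it spiro to the pyran at C3a. C3a is the only lasting new stereocentre: allylic 1,3-strain with the exocyclic C3a=C7a bond holds the C3 methyl group pseudoaxial (aryl pseudoequatorial), so C4 bonds to the opposite face and ends trans to the methyl group on the pyran ring, which becomes the cis relation on the later furan ring, while the C4 methoxy centre is erased in the elimination. Periselectivity is secured because the ring locks the diene C2′=C1′–C3a=C7a s-trans, so no other triene can fold, and because the silyl group blocks closure through oxygen to a 2H-pyran.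

Step 9
Reactants: 14 (4R,5S,6S)-9,10-dimethoxy-5-methyl-4-(3,4,5-trimethoxyphenyl)-3-oxaspiro[5.5]undeca-1,8,10-trien-7-one
Product: 16 2-[(2R,3S,3aS)-5-methoxy-3-methyl-6-oxo-2-(3,4,5-trimethoxyphenyl)-2,3-dihydro-1-benzofuran-3a(6H)-yl]acetaldehyde, via lactol 15 (not isolated)
Conditions: TsOH·H2O (cat.), THF–H2O 9:1, 0 °C to rt
Reagents that add atoms: water, O
Why: Enol ether hydrolysis gives lactol 15, whose open form adds the C2 hydroxyl to the C7a ketone (5-exo-trig), and dehydration followed by water attack at C6 with loss of methanol (vinylogous transesterification) gives the cross-conjugated dienone, with C2 retained because the C2–O1 bond is never broken.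

Step 10
Reactants: 16 2-[(2R,3S,3aS)-5-methoxy-3-methyl-6-oxo-2-(3,4,5-trimethoxyphenyl)-2,3-dihydro-1-benzofuran-3a(6H)-yl]acetaldehyde
Product: 17 (2R,3S,3aS)-3a-allyl-5-methoxy-3-methyl-2-(3,4,5-trimethoxyphenyl)-3,3a-dihydro-1-benzofuran-6(2H)-one (target)
Conditions: Ph3PCH3Br, KN(SiMe3)2, THF, 0 °C; then 16, −78 to 0 °C
Reagents that add atoms: methyltriphenylphosphonium bromide, C[P+](c1ccccc1)(c1ccccc1)c1ccccc1.[Br-]
Why: Wittig methylenation should take the aldehyde selectively, because the C6 carbonyl is a deactivated vinylogous ester, and no stereocentre is touched.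

Compound list
1 | pent-1-en-3-one | C=CC(=O)CC | starting material
2 | (Z)-triethyl(penta-1,3-dien-3-yloxy)silane | C/C=C(\O[Si](CC)(CC)CC)C=C | intermediate
3 | 3,4,5-trimethoxybenzaldehyde | COc1cc(C=O)cc(OC)c1OC | starting material
4 | (2R,3R)-3-methyl-4-(triethylsilyloxy)-2-(3,4,5-trimethoxyphenyl)-3,6-dihydro-2H-pyran | CC[Si](CC)(CC)OC1=CCO[C@@H](c2cc(OC)c(OC)c(OC)c2)[C@H]1C | intermediate
5 | (2R,3R)-3-methyl-2-(3,4,5-trimethoxyphenyl)-3,6-dihydro-2H-pyran-4-yl trifluoromethanesulfonate | O=S(=O)(OC1=CCO[C@@H](c2cc(OC)c(OC)c(OC)c2)[C@H]1C)C(F)(F)F | intermediate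
6 | 2,2-dimethoxyacetaldehyde | COC(OC)C=O | starting material
7 | rac-1,1-dimethoxybut-3-yn-2-ol | C#CC(O)C(OC)OC | intermediate
8 | rac-3,4,4-trimethoxybut-1-yne | C#CC(OC)C(OC)OC | intermediate
9 | 4,5,5-trimethoxy-1-[(2R,3S)-3-methyl-2-(3,4,5-trimethoxyphenyl)-3,6-dihydro-2H-pyran-4-yl]pent-2-yn-1-one (chain methoxy carbon unassigned, both epimers) | COC(OC)C(OC)C#CC(=O)C1=CCO[C@@H](c2cc(OC)c(OC)c(OC)c2)[C@H]1C | intermediate
10 | (E)-3,4,5,5-tetramethoxy-1-[(2R,3S)-3-methyl-2-(3,4,5-trimethoxyphenyl)-3,6-dihydro-2H-pyran-4-yl]pent-2-en-1-one (not isolated) | COC(OC)C(OC)/C(OC)=C\C(=O)C1=CCO[C@@H](c2cc(OC)c(OC)c(OC)c2)[C@H]1C | intermediate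
11 | (2E,4Z)-3,4,5-trimethoxy-1-[(2R,3S)-3-methyl-2-(3,4,5-trimethoxyphenyl)-3,6-dihydro-2H-pyran-4-yl]penta-2,4-dien-1-one | CO/C=C(OC)/C(OC)=C\C(=O)C1=CCO[C@@H](c2cc(OC)c(OC)c(OC)c2)[C@H]1C | intermediate
12 | (2R,3S)-4-[(2E,4Z)-1-(tert-butyldimethylsilyloxy)-3,4,5-trimethoxypenta-2,4-dien-1-ylidene]-3-methyl-2-(3,4,5-trimethoxyphenyl)-3,4-dihydro-2H-pyran (either geometry at the exocyclic bond, not isolated) | CO/C=C(OC)/C(OC)=C\C(O[Si](C)(C)C(C)(C)C)=C1C=CO[C@@H](c2cc(OC)c(OC)c(OC)c2)[C@H]1C | intermediate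
13 | (4R,5S,6S)-7-(tert-butyldimethylsilyloxy)-9,10,11-trimethoxy-5-methyl-4-(3,4,5-trimethoxyphenyl)-3-oxaspiro[5.5]undeca-1,7,9-triene (C11 transient and unassigned, not isolated) | COC1C(OC)=C(OC)C=C(O[Si](C)(C)C(C)(C)C)[C@]12C=CO[C@@H](c3cc(OC)c(OC)c(OC)c3)[C@H]2C | intermediate
14 | (4R,5S,6S)-9,10-dimethoxy-5-methyl-4-(3,4,5-trimethoxyphenyl)-3-oxaspiro[5.5]undeca-1,8,10-trien-7-one (ring CH=, the future C4, trans to the methyl group on the pyran) | O=C1C=C(OC)C(OC)=C[C@@]12C=CO[C@@H](c3cc(OC)c(OC)c(OC)c3)[C@H]2C | intermediate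
15 | (4R,5S,6S)-2-hydroxy-9,10-dimethoxy-5-methyl-4-(3,4,5-trimethoxyphenyl)-3-oxaspiro[5.5]undeca-8,10-dien-7-one (both anomers, not isolated) | O=C1C=C(OC)C(OC)=C[C@@]12CC(O)O[C@@H](c3cc(OC)c(OC)c(OC)c3)[C@H]2C | intermediate
16 | 2-[(2R,3S,3aS)-5-methoxy-3-methyl-6-oxo-2-(3,4,5-trimethoxyphenyl)-2,3-dihydro-1-benzofuran-3a(6H)-yl]acetaldehyde | O=CC[C@]12C=C(OC)C(=O)C=C1O[C@@H](c1cc(OC)c(OC)c(OC)c1)[C@H]2C | intermediate
17 | (2R,3S,3aS)-3a-allyl-5-methoxy-3-methyl-2-(3,4,5-trimethoxyphenyl)-3,3a-dihydro-1-benzofuran-6(2H)-one | C=CC[C@]12C=C(OC)C(=O)C=C1O[C@@H](c1cc(OC)c(OC)c(OC)c1)[C@H]2C | target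

Total step count: 10. Longest linear sequence: 8 steps (1, 2, 3, 6, 7, 8, 9, 10).

Steps most likely to fail

Step 8. The closure at the fully substituted terminus may be slow enough that a 1,5-hydrogen shift from C3 or thermal decay of the electron-rich tetraene takes over.

Step 9. The freed aldehyde may be attacked by the nucleophilic C7 in an aldol process, and prolonged acid may ionise the benzylic C2–O1 bond and epimerise C2.
- The fallback removes the aldehyde before the oxygen transfer and sets out from 14.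
- Oxalic acid on wet silica gel in CH2Cl2 stops the hydrolysis at lactol 15, which is isolated.
- Excess Ph3P=CH2 methylenates its open form and gives hydroxy dienone F1.
- A catalytic amount of camphorsulfonic acid in moist CH2Cl2 closes O1 onto C7a with loss of methanol. This returns to the route at 17.

Step 2. The electron-rich aromatic aldehyde may react sluggishly, and a stepwise Mukaiyama aldol pathway may erode the endo and facial selectivity.
- The fallback builds the same ring from an auxiliary-controlled aldol and sets out from 3.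
- An Evans syn-aldol reaction with (R)-4-benzyl-3-propionyloxazolidin-2-one (Bu2BOTf, Et3N, CH2Cl2, −78 °C) gives aldol imide F2.
- AlMe3 and MeNHOMe·HCl give N-methoxy-N-methylamide F3.
- CH2=CHMgBr gives hydroxy enone F4.
- A sulfonic acid resin closes it by 6-endo oxa-Michael addition to pyranone F5.
- Kinetic deprotonation at the CH2 group (LDA, THF, −78 °C) and PhNTf2 return to the route at 5.

Further compounds
F1 | step 9 | (6S)-6-allyl-6-[(1R,2S)-1-hydroxy-1-(3,4,5-trimethoxyphenyl)propan-2-yl]-3,4-dimethoxycyclohexa-2,4-dien-1-one | C=CC[C@@]1(C=C(OC)C(OC)=CC1=O)[C@H](C)[C@@H](O)c1cc(OC)c(OC)c(OC)c1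
F2 | step 2 | (R)-4-benzyl-3-[(2R,3R)-3-hydroxy-2-methyl-3-(3,4,5-trimethoxyphenyl)propanoyl]oxazolidin-2-one | O[C@@H](c1cc(OC)c(OC)c(OC)c1)[C@H](C(=O)N1C(=O)OC[C@H]1Cc1ccccc1)C
F3 | step 2 | (2R,3R)-3-hydroxy-N-methoxy-N,2-dimethyl-3-(3,4,5-trimethoxyphenyl)propanamide | O[C@@H](c1cc(OC)c(OC)c(OC)c1)[C@H](C(=O)N(C)OC)C
F4 | step 2 | (4R,5R)-5-hydroxy-4-methyl-5-(3,4,5-trimethoxyphenyl)pent-1-en-3-one | O[C@@H](c1cc(OC)c(OC)c(OC)c1)[C@H](C(=O)C=C)C
F5 | step 2 | (2R,3R)-3-methyl-2-(3,4,5-trimethoxyphenyl)tetrahydro-4H-pyran-4-one | O=C1CCO[C@@H](c2cc(OC)c(OC)c(OC)c2)[C@H]1C
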